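## Retrosynthetic overview

1. Ester C–O: the target comes from the cis-(2R,3R)-3-hydroxy-2-isopropenyl-dihydrobenzofuran and angelic acid, coupled last through a mixed anhydride without DMAP.
2. C2–C3 bond, vinyl–CH3 bond, both stereocentres and the dihydrofuran ring: one Ni(cod)2/chiral phosphoramidite methylative cyclization of a 5-acetyl-2-(allenyloxy)benzaldehyde with Me2Zn. The allene/methyl-nickel pair acts as a 1-aryloxy-2-methylallyl anion, an α-oxygenated carbanion that attacks the aldehyde carbon, so two carbons that are both acceptors in normal polarity are joined.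
3. The allenyl ether comes from a propargyl ether by KOt-Bu isomerization; the acetyl group is carried as a 1-ethoxyvinyl group (from the aryl bromide and tributyl(1-ethoxyvinyl)stannane) until the base step is over.
4. The bromo propargyl ether comes from 2-hydroxy-3,4-dimethoxybenzaldehyde by para-bromination and O-propargylation in one flask.
5. Ring order: the benzene ring is bought complete; the dihydrofuran ring is the only ring formed, in the key step.

Assumption: the five starting materials are catalogue items, and because the sense of induction of the phosphoramidite in step 4 cannot be predicted, the ligand antipode that gives (2R,3R) is meant and is written as (R)-SIPHOS-PE.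

## Route

Step 1
Reactants: 1 2-hydroxy-3,4-dimethoxybenzaldehyde; 2 propargyl bromide
Product: 4 5-bromo-3,4-dimethoxy-2-(prop-2-yn-1-yloxy)benzaldehyde, via bromophenol 3 (not isolated)
Conditions: NBS (1.0 equiv), DMF, 0 °C to rt, 1 h; then K2CO3 (3 equiv), 2 (2.2 equiv), rt, 6 h
Reagents that add atoms: N-bromosuccinimide (O=C1CCC(=O)N1Br); propargyl bromide 2 (C#CCBr)
Why: Electrophilic aromatic bromination goes para to the free phenol OH (C5, also ortho to the 4-OMe, whereas C6 is deactivated by the ortho CHO), and Williamson O-alkylation of the phenoxide follows in the same DMF solution; the excess of 2 and K2CO3 allows for N-alkylation of the succinimide formed.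

Step 2
Reactants: 4 5-bromo-3,4-dimethoxy-2-(prop-2-yn-1-yloxy)benzaldehyde; 5 tributyl(1-ethoxyvinyl)stannane
Product: 6 5-(1-ethoxyethenyl)-3,4-dimethoxy-2-(prop-2-yn-1-yloxy)benzaldehyde
Conditions: 5 (1.2 equiv), Pd(PPh3)4 (5 mol %), toluene, 100 °C, 6 h; chromatography on K2CO3-doped silica
Reagents that add atoms: tributyl(1-ethoxyvinyl)stannane 5 (CCCC[Sn](CCCC)(CCCC)C(=C)OCC)
Why: Stille cross-coupling (oxidative addition of the aryl bromide to zerovalent palladium, Sn-to-Pd transmetalation, reductive elimination) attaches a masked acetyl carbon under neutral conditions that spare the aldehyde, terminal alkyne and propargyl ether; the enol ether is kept so that no enolizable ketone is present in the basic step that follows.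

Step 3
Reactants: 6 5-(1-ethoxyethenyl)-3,4-dimethoxy-2-(prop-2-yn-1-yloxy)benzaldehyde
Product: 8 5-acetyl-3,4-dimethoxy-2-(propa-1,2-dien-1-yloxy)benzaldehyde, via allenyl enol ether 7 (not isolated)
Conditions: KOt-Bu (0.3 equiv), THF, 0 °C to rt, 1 h; then 0.5 M aq. HCl, THF, 0 °C, 20 min
Reagents that add atoms: water (O)
Why: Base-catalysed prototropic propargyl-to-allenyl isomerization gives the aryloxyallene as the kinetic product, and acid hydrolysis of the α-ethoxystyrene, which is much faster than hydrolysis of the electron-poor aryloxyallene, then releases the acetyl group.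

Step 4
Reactants: 8 5-acetyl-3,4-dimethoxy-2-(propa-1,2-dien-1-yloxy)benzaldehyde; 9 dimethylzinc
Product: 11 1-[(2R,3R)-3-hydroxy-6,7-dimethoxy-2-(prop-1-en-2-yl)-2,3-dihydro-1-benzofuran-5-yl]ethan-1-one (2,3-cis), via methylzinc alkoxide 10 (not isolated)
Conditions: Ni(cod)2 (10 mol %), (R)-SIPHOS-PE (12 mol %), 9 (2.5 equiv), toluene/THF, 0 °C, slow addition of 8 over 2 h; then sat. aq. NH4Cl
Reagents that add atoms: dimethylzinc 9 (C[Zn]C)
Why: Proposed new method: zerovalent nickel carrying the phosphoramidite couples the aldehyde carbon with the oxygen-bearing allene carbon by oxidative cyclization to a five-membered oxanickelacycle in which the O–Ni and alkenyl–Ni bonds must lie on one face, which fixes the 2,3-cis relationship, while the ligand selects the aldehyde face to give (2R,3R); Me2Zn then transmetalates and C(sp2)–CH3 reductive elimination creates the isopropenyl group, so the allene/methyl-nickel pair is in effect a 1-aryloxy-2-methylallyl anion adding to the aldehyde; the closest known reaction types are the ligand-free Ni(cod)2/organozinc alkylative cyclization of allenyl aldehydes to cis homoallylic alcohols and the Ni(cod)2/spiro-phosphoramidite enantioselective methylative coupling of alkynes, aldehydes and Me2Zn.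

Step 5
Reactants: 11 1-[(2R,3R)-3-hydroxy-6,7-dimethoxy-2-(prop-1-en-2-yl)-2,3-dihydro-1-benzofuran-5-yl]ethan-1-one; 12 angelic acid
Product: 14 (2R,3R)-5-acetyl-6,7-dimethoxy-2-(prop-1-en-2-yl)-2,3-dihydro-1-benzofuran-3-yl (2Z)-2-methylbut-2-enoate (CNP0113631.1), via mixed anhydride 13 (not isolated)
Conditions: 12 (1.5 equiv), 2,4,6-trichlorobenzoyl chloride (1.5 equiv), Et3N (3 equiv), toluene, rt, 2 h; then 11, 75 °C, 12 h, no DMAP
Reagents that add atoms: angelic acid 12 (C/C=C(/C)C(=O)O); 2,4,6-trichlorobenzoyl chloride (O=C(Cl)c1c(Cl)cc(Cl)cc1Cl; its atoms end up in 13 only)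
Why: Yamaguchi-type mixed-anhydride esterification, in which the alcohol attacks the unhindered angeloyl carbonyl of 13; leaving out the nucleophilic catalyst avoids the addition–rotation pathway that turns angelate into tiglate, and acylation on oxygen leaves C2 and C3 untouched.

## Compound list

1 | 2-hydroxy-3,4-dimethoxybenzaldehyde | COc1ccc(C=O)c(O)c1OC | starting material
2 | propargyl bromide (3-bromoprop-1-yne) | C#CCBr | starting material
3 | 5-bromo-2-hydroxy-3,4-dimethoxybenzaldehyde | COc1c(Br)cc(C=O)c(O)c1OC | intermediate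
4 | 5-bromo-3,4-dimethoxy-2-(prop-2-yn-1-yloxy)benzaldehyde | COc1c(Br)cc(C=O)c(OCC#C)c1OC | intermediate
5 | tributyl(1-ethoxyvinyl)stannane | CCCC[Sn](CCCC)(CCCC)C(=C)OCC | starting material
6 | 5-(1-ethoxyethenyl)-3,4-dimethoxy-2-(prop-2-yn-1-yloxy)benzaldehyde | C=C(OCC)c1cc(C=O)c(OCC#C)c(OC)c1OC | intermediate
7 | 5-(1-ethoxyethenyl)-3,4-dimethoxy-2-(propa-1,2-dien-1-yloxy)benzaldehyde | C=C(OCC)c1cc(C=O)c(OC=C=C)c(OC)c1OC | intermediate
8 | 5-acetyl-3,4-dimethoxy-2-(propa-1,2-dien-1-yloxy)benzaldehyde | CC(=O)c1cc(C=O)c(OC=C=C)c(OC)c1OC | intermediate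
9 | dimethylzinc | C[Zn]C | starting material
10 | methylzinc (2R,3R)-5-acetyl-6,7-dimethoxy-2-(prop-1-en-2-yl)-2,3-dihydro-1-benzofuran-3-olate | C=C(C)[C@H]1Oc2c(cc(C(C)=O)c(OC)c2OC)[C@H]1O[Zn]C | intermediate
11 | 1-[(2R,3R)-3-hydroxy-6,7-dimethoxy-2-(prop-1-en-2-yl)-2,3-dihydro-1-benzofuran-5-yl]ethan-1-one | C=C(C)[C@H]1Oc2c(cc(C(C)=O)c(OC)c2OC)[C@H]1O | intermediate
12 | angelic acid, (2Z)-2-methylbut-2-enoic acid | C/C=C(/C)C(=O)O | starting material
13 | (2Z)-2-methylbut-2-enoic 2,4,6-trichlorobenzoic anhydride | C/C=C(/C)C(=O)OC(=O)c1c(Cl)cc(Cl)cc1Cl | intermediate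
14 | (2R,3R)-5-acetyl-6,7-dimethoxy-2-(prop-1-en-2-yl)-2,3-dihydro-1-benzofuran-3-yl (2Z)-2-methylbut-2-enoate | C=C(C)[C@H]1Oc2c(cc(C(C)=O)c(OC)c2OC)[C@H]1OC(=O)/C(C)=C\C | target

## Step count and risk

Total steps: 5. Longest linear sequence: 5 (1 → 4 → 6 → 8 → 11 → 14).

The three steps most likely to fail:

**Step 4 (key cyclization).** The enantioselectivity is unproven, and six-ring closure at the central allene carbon or direct methyl addition to the aldehyde may compete. The fallback sets out from 8. CuCl (5 mol %), Ph-BPE (6 mol %, with the enantiomer chosen for (2R,3R)), NaOt-Bu (10 mol %) and B2pin2 (1.1 equiv) in THF at rt add boron to the central allene carbon; the resulting γ-aryloxyallylcopper adds to the aldehyde through a cyclic transition state. This gives the cis alkenylboronate 1-[(2R,3R)-3-hydroxy-6,7-dimethoxy-2-[1-(4,4,5,5-tetramethyl-1,3,2-dioxaborolan-2-yl)ethenyl]-2,3-dihydro-1-benzofuran-5-yl]ethan-1-one F1. Suzuki–Miyaura methylation (Pd2(dba)3, P(o-tol)3, MeI, K2CO3, DMF/H2O, 60 °C) then turns C–B into C–CH3 and comes back to the route at 11.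

**Step 3 (isomerization beside a free aldehyde).** The acetylide or allenyl anion may add to the aldehyde, and the allene may not survive the acid hydrolysis. The fallback sets out from 6. HC(OMe)3, MeOH and catalytic pyridinium p-toluenesulfonate at rt mask both carbonyl functions, giving 1-(dimethoxymethyl)-5-(1,1-dimethoxyethyl)-3,4-dimethoxy-2-(prop-2-yn-1-yloxy)benzene F2. KOt-Bu (0.2 equiv) in THF at rt isomerizes it, with no electrophilic carbonyl present, to 1-(dimethoxymethyl)-5-(1,1-dimethoxyethyl)-3,4-dimethoxy-2-(propa-1,2-dien-1-yloxy)benzene F3. Aqueous oxalic acid (5 %) in THF at 0 °C unmasks both carbonyls and comes back to the route at 8.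

**Step 5 (angeloylation).** Isomerization to the tiglate, or elimination or ionization of the benzylic cis ester at 75 °C, may occur. The fallback sets out from 11. DCC, DMAP (5 mol %) and 2-[bis(2,2,2-trifluoroethoxy)phosphoryl]propanoic acid in CH2Cl2 at 0 °C give (2R,3R)-5-acetyl-6,7-dimethoxy-2-(prop-1-en-2-yl)-2,3-dihydro-1-benzofuran-3-yl 2-[bis(2,2,2-trifluoroethoxy)phosphoryl]propanoate F4 (both epimers at the phosphonate carbon). KN(SiMe3)2 (1.0 equiv) and 18-crown-6 in THF at −78 °C, then acetaldehyde, build the Z-trisubstituted alkene on the ester by Still–Gennari olefination and come back to the route at 14.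

## Further compounds

F1 | step 4 | 1-[(2R,3R)-3-hydroxy-6,7-dimethoxy-2-[1-(4,4,5,5-tetramethyl-1,3,2-dioxaborolan-2-yl)ethenyl]-2,3-dihydro-1-benzofuran-5-yl]ethan-1-one | C=C(B1OC(C)(C)C(C)(C)O1)[C@H]1Oc2c(cc(C(C)=O)c(OC)c2OC)[C@H]1O
F2 | step 3 | 1-(dimethoxymethyl)-5-(1,1-dimethoxyethyl)-3,4-dimethoxy-2-(prop-2-yn-1-yloxy)benzene | COC(OC)c1cc(C(C)(OC)OC)c(OC)c(OC)c1OCC#C
F3 | step 3 | 1-(dimethoxymethyl)-5-(1,1-dimethoxyethyl)-3,4-dimethoxy-2-(propa-1,2-dien-1-yloxy)benzene | COC(OC)c1cc(C(C)(OC)OC)c(OC)c(OC)c1OC=C=C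
F4 | step 5 | (2R,3R)-5-acetyl-6,7-dimethoxy-2-(prop-1-en-2-yl)-2,3-dihydro-1-benzofuran-3-yl 2-[bis(2,2,2-trifluoroethoxy)phosphoryl]propanoate | C=C(C)[C@H]1Oc2c(cc(C(C)=O)c(OC)c2OC)[C@H]1OC(=O)C(C)P(=O)(OCC(F)(F)F)OCC(F)(F)F
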